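At 10 min the flask hardest to call is Thursday's, where second substrate stands well above starting material, so we reckon how fast target is lost there.

| flask | starting material | second substrate | enzyme | remark | time |
|---|---|---|---|---|---|
| south | 0.20 M | 0.22 M | 39 µM | run made earlier |  |
| north | 0.20 M | 0.22 M | 150 µM | run made earlier |  |
| north-east | 0.20 M | 0.31 M | 60 µM | run made earlier |  |
| Saturday's | 0.20 M | 0.220 M | 60 µM |  | 10 min |
| Sunday's | 0.20 M | 0.120 M | 60 µM |  | 10 min |
| Wednesday's | 0.60 M | 0.150 M | 100 µM |  | 10 min |
| Thursday's | 0.050 M | 0.600 M | 30 µM |  | 10 min |

| run | time / min | target / % | starting material / % |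
|---|---|---|---|
| south | 0.833 | 53 | 39 |
| south | 1.33 | 70 | 27 |
| south | 2.00 | 72 | 15 |
| south | 4.00 | 83 | 6 |
| south | 6.00 | 84 | 7 |
| south | 10.0 | 87 | 5 |
| north | 0.667 | 88 | 11 |
| north | 2.00 | 92 | 1 |
| north | 4.00 | 93 | 2 |
| north | 5.00 | 92 | 0 |
| north | 8.00 | 95 | 0 |
| north | 10.0 | 91 | 0 |
| north-east | 2.00 | 90 | 1 |
| north-east | 4.00 | 82 | 2 |
| north-east | 6.00 | 76 | 0 |
| north-east | 8.00 | 69 | 2 |
| north-east | 10.0 | 66 | 0 |

(standard deviation of a reading: 2 percentage points)

- the earlier runs were read with a standard deviation of 2 percentage points

- ranking by amount of target, in percent of the starting material charged, from high to low, at 10 min (Saturday's / Sunday's / Wednesday's / Thursday's)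
- the same order at 2.0 min (Saturday's / Sunday's / Wednesday's / Thursday's)
- the amount of target, in percent of the starting material charged of the flask you put first, at 10 min
- the amount of target, in percent of the starting material charged of the flask you put last, at 10 min

In the north-east run, starting material reads 1% at 2.00 min, yet target keeps falling, from 90% to 66% at 10.0 min. We count one second substrate for each starting material turned into target and another for each target lost. By that count, c(second substrate) goes from 0.0900 M to 0.0420 M. Dividing the logarithmic fall per minute by the mean of these gives 0.587 /M/min, our loss constant: the fraction of target lost per minute for each mole per litre of second substrate. It is a reading from a run at one enzyme charge, and taking it as independent of enzyme is our choice, which these runs do not test.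

In Thursday's flask, the excess of second substrate makes the loss nearly pseudo-first-order. After the starting material has been turned over, the rate starts at 0.323 /min. Each target lost takes a second substrate with it, so c(second substrate) sinks to about 0.502 M, and the rate slows by a factor of just 0.913. Kept up over 10 min, the mean rate of 0.309 /min leaves 4.55% of target by our reckoning, so Thursday's comes last.

The forecast gives Saturday's > Sunday's > Wednesday's > Thursday's at 10 min and Saturday's > Thursday's > Sunday's > Wednesday's at 2.0 min, with 90% for the first flask and 17% for the last. It takes “both steps proportional to enzyme”, and its last figure stands above ours.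

The flasks give Saturday's > Sunday's > Wednesday's > Thursday's and Saturday's > Thursday's > Sunday's > Wednesday's, with 89.5% and 5.00%, so the forecast's last figure is 12 points too high.

    starting material + enzyme ⇌ starting complex (K = 6.40 /M, k = 4400 /M/s)
    second substrate + starting complex ⇌ ternary complex (K = 5.90 /M, k = 3100 /M/s)
    ternary complex → enzyme + target (k = 330 /s)
    enzyme → spent catalyst (k = 4.00 × 10⁻⁶ /s)
    second substrate + target → over-reaction product (k = 0.0100 /M/s)

The step from target to over-reaction product carries no enzyme. In Thursday's flask, target reaches 100% without that step, against 5.00% with it. The loss constant serves again on a neighbour of Saturday's flask, with 0.12 M of starting material and the other charges as in Saturday's. Once that starting material has been counted as target, c(second substrate) stands at 0.100 M, below the 0.12 M of target, and the rate starts at 0.0587 /min. Each target lost takes one second substrate with it, so target stays 0.0200 M ahead, and integrating the loss with that difference leaves about 64.3% of target and c(second substrate) at 0.0572 M by our reckoning. The computed flask holds 64.3%.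

The readings were computed with made-up constants; the scatter is artificial.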